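**Retrosynthetic overview**

1. Ring numbering used below: C1 quaternary carbon (Me, 4-methylpent-3-enyl), C2=C3 (Z), C4 (O-acyl), C5 (Me, OH), C6=C7 (Z), C8 (C=O), C9 (CH2OH)=C10 (ring-cis), C11.
2. Enabling feature: the cis-γ-hydroxy-enone C5(OH)–C6=C7–C8(=O) is the ring-opened, transposed form of a 2-methylfuran-3(2H)-one (ring O between C5 and C8, C6=O). That ring makes C5–H the only readily enolisable site (aromatic enolate), locks the enolate geometry and later the Z-C6=C7 bond; quaternary C1 makes the C2=C3–C4 (Z)-enal non-enolisable.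
3. Target ⇐ desilylation ⇐ Luche reduction/acid transposition (furanone opened to C5–OH/C8=O) ⇐ O-senecioylation ⇐ C4–C5 boron aldol macrocyclisation of furanone–enal 18 (11-membered ring; C4 and C5 set together).
4. 18 ⇐ alkenyl iodide 12 + CO + but-3-yn-2-ol (carbonylative Sonogashira, amine-mediated furanone closure); 12 ⇐ aldehyde 9 (iodo-Wittig) ⇐ (S)-enyne 5.
5. 5 ⇐ geraniol by copper-catalysed enantioselective allylic substitution with an alkynylalane (sets C1; alkyne becomes Z-C2=C3, vinyl becomes C11–C10). Ring order: furanone (step 10), 11-membered carbocycle (step 12), furanone opened (step 14).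

Key step: step 12

Assumption: the target is taken as the open cis-γ-hydroxy-enone of the assigned structure; its five-membered hemiketal (C5–O–C8) is a ring–chain tautomer of the same compound.
Assumption: (−)-Ipc2BOTf is taken to direct the ring-locked Z-type boron enolate to the Si face of the aldehyde; if the sense proves opposite, the antipodal reagent from (−)-α-pinene is used and nothing else changes.

**Route**

Step 1
Reactants: 1 geraniol
Product: 2 geranyl diethyl phosphate
Conditions: ClP(O)(OEt)2, pyridine, CH2Cl2, 0 °C to rt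
Reagents that add atoms: diethyl chlorophosphate CCOP(=O)(Cl)OCC
Why: Phosphorylation of the primary allylic alcohol (phosphate ester formation) installs the leaving group for SN2'-selective copper-catalysed allylic substitution.

Step 2
Reactants: 2 geranyl diethyl phosphate; 3 tert-butyldimethyl(prop-2-yn-1-yloxy)silane
Product: 5 (S)-tert-butyl[(4-ethenyl-4,8-dimethylnon-7-en-2-yn-1-yl)oxy]dimethylsilane, via alkynylalane 4 (not isolated)
Conditions: 3, i-Bu2AlH, Et3N (5 mol %), hexanes, 22 °C; then 2, CuCl2·2H2O (5 mol %), chiral sulfonate-bearing imidazolinium salt (NHC precursor, 5 mol %), THF, −15 °C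
Reagents that add atoms: none
Why: Copper–NHC-catalysed enantioselective allylic substitution (SN2') with an alkynylaluminium reagent should deliver the alkynyl group to the disubstituted alkene terminus and set quaternary C1 by catalyst control, the ligand enantiomer being the one that gives (S)-5.

Step 3
Reactants: 5 (S)-enyne silyl ether
Product: 6 tert-butyl{[(2Z,4S)-4-ethenyl-4,8-dimethylnona-2,7-dien-1-yl]oxy}dimethylsilane
Conditions: H2 (1 atm), Pd/CaCO3 poisoned with Pb(OAc)2 (Lindlar catalyst), quinoline, EtOAc/hexanes, rt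
Reagents that add atoms: none
Why: Lindlar semi-hydrogenation adds H2 syn to the alkyne and should stop at the (Z)-alkene C2=C3, the alkyne being adsorbed far more strongly than the vinyl and trisubstituted alkenes.

Step 4
Reactants: 6 (Z)-triene silyl ether
Product: 8 (3S,4Z)-6-(tert-butyldimethylsilyloxy)-3-methyl-3-(4-methylpent-3-en-1-yl)hex-4-en-1-ol, via alkylborane 7 (not isolated)
Conditions: 9-BBN, THF, 0 °C to rt; then NaOH, H2O2, H2O, 0 °C
Reagents that add atoms: hydrogen peroxide OO
Why: Anti-Markovnikov hydroboration–oxidation, in which 9-BBN should react only with the monosubstituted vinyl group because the (Z)-alkene beside the quaternary carbon and the trisubstituted alkene are much slower.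

Step 5
Reactants: 8 primary alcohol
Product: 9 (3S,4Z)-6-(tert-butyldimethylsilyloxy)-3-methyl-3-(4-methylpent-3-en-1-yl)hex-4-enal
Conditions: Dess–Martin periodinane, NaHCO3, CH2Cl2, 0 °C to rt
Reagents that add atoms: none
Why: Buffered Dess–Martin oxidation of the primary alcohol to the aldehyde leaves the silyl ether and all alkenes untouched.

Step 6
Reactants: 9 aldehyde
Product: 10 ethyl (2Z,5S,6Z)-8-(tert-butyldimethylsilyloxy)-2-iodo-5-methyl-5-(4-methylpent-3-en-1-yl)octa-2,6-dienoate
Conditions: Ph3P=CHCO2Et, N-iodosuccinimide, CH2Cl2, −20 °C; then 9, −20 °C to rt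
Reagents that add atoms: ethyl (triphenylphosphoranylidene)acetate CCOC(=O)C=P(c1ccccc1)(c1ccccc1)c1ccccc1; N-iodosuccinimide O=C1CCC(=O)N1I
Why: Wittig olefination with the iodo-ylide Ph3P=C(I)CO2Et formed in the flask should give mainly the (Z)-2-iodoenoate (ester trans to the chain, as for stabilised ylides), which fixes the later ring-cis relation of C8 and C11; the minor E isomer is removed by chromatography.

Step 7
Reactants: 10 iodoenoate
Product: 11 (2Z,5S,6Z)-8-(tert-butyldimethylsilyloxy)-2-iodo-5-methyl-5-(4-methylpent-3-en-1-yl)octa-2,6-dien-1-ol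
Conditions: i-Bu2AlH, CH2Cl2, −78 °C; aqueous potassium sodium tartrate (KNaC4H4O6)
Reagents that add atoms: none
Why: Low-temperature i-Bu2AlH reduction of the conjugated ester to the allylic alcohol (1,2-reduction) should not touch the alkenyl iodide or the silyl ether.

Step 8
Reactants: 11 iodo allylic alcohol
Product: 12 tert-butyldiphenylsilyl ether of 11
Conditions: TBDPSCl, imidazole, DMF, rt
Reagents that add atoms: tert-butyl(chloro)diphenylsilane CC(C)(C)[Si](Cl)(c1ccccc1)c1ccccc1
Why: Silylation of the primary alcohol as a tert-butyldiphenylsilyl ether, which outlasts the acid that later removes the tert-butyldimethylsilyl group.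

Step 9
Reactants: 12 alkenyl iodide; 13 but-3-yn-2-ol (racemic)
Product: 14 (6Z,9S,10Z)-12-(tert-butyldimethylsilyloxy)-6-[(tert-butyldiphenylsilyloxy)methyl]-2-hydroxy-9-methyl-9-(4-methylpent-3-en-1-yl)dodeca-6,10-dien-3-yn-5-one (both C2 epimers)
Conditions: PdCl2(PPh3)2 (5 mol %), CuI (2 mol %), CO (1 atm), Et3N, THF, rt
Reagents that add atoms: carbon monoxide [C-]#[O+]
Why: Carbonylative Sonogashira coupling, in which oxidative addition with retention of alkene geometry, CO insertion and capture of the acylpalladium by the copper acetylide (faster than by the secondary hydroxyl) should give the cross-conjugated ynone.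

Step 10
Reactants: 14 γ-hydroxy enynone
Product: 17 5-[(2Z,5S,6Z)-1-(tert-butyldiphenylsilyloxy)-8-hydroxy-5-methyl-5-(4-methylpent-3-en-1-yl)octa-2,6-dien-2-yl]-2-methylfuran-3(2H)-one (both furanone epimers), via β-amino enone 15 (not isolated), via silyl furanone 16 (not isolated)
Conditions: Et2NH, EtOH, rt; then 1 M HCl, THF, rt
Reagents that add atoms: water O
Why: Conjugate addition of Et2NH to the ynone gives a β-amino enone that aqueous acid hydrolyses and closes by attack of the hydroxyl on the C8 carbonyl (5-exo-trig, loss of water) to the furan-3(2H)-one, and the same acid cleaves the primary tert-butyldimethylsilyl ether while the tert-butyldiphenylsilyl ether survives; the furanone C5 centre forms as both epimers, which is of no consequence.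

Step 11
Reactants: 17 furanone allylic alcohol
Product: 18 (2Z,4S,6Z)-8-(tert-butyldiphenylsilyloxy)-4-methyl-7-(5-methyl-4-oxo-4,5-dihydrofuran-2-yl)-4-(4-methylpent-3-en-1-yl)octa-2,6-dienal
Conditions: Dess–Martin periodinane, NaHCO3, CH2Cl2, 0 °C
Reagents that add atoms: none
Why: Buffered Dess–Martin oxidation of the (Z)-allylic alcohol should give the (Z)-enal without Z/E isomerisation, and the enal cannot enolise because C1 is quaternary; it is used at once.

Step 12
Reactants: 18 furanone (Z)-enal
Product: 21 aldol macrocycle [(1S,2Z,4R,5R,9Z)-9-[(tert-butyldiphenylsilyloxy)methyl]-4-hydroxy-1,5-dimethyl-1-(4-methylpent-3-en-1-yl)-5,8-epoxycycloundeca-2,7,9-trien-6-one], via boron enolate 19 (not isolated), via boron aldolate 20 (not isolated)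
Conditions: (−)-Ipc2BOTf (from (−)-Ipc2BH and TfOH, 2.5 equiv), i-Pr2NEt (3 equiv), CH2Cl2, −78 °C, slow addition of 18 (final 1 mM), then −78 to −40 °C; H2O2, pH 7 buffer, MeOH, 0 °C
Reagents that add atoms: none
Why: Proposed new method: reagent-controlled boron aldol macrocyclisation of a furan-3(2H)-one, the closest known types being the syn-aldol of Z-enol diisopinocampheylborinates of ketones with aldehydes, metal-enolate macro-aldolisations and C2-aldol reactions of furan-3(2H)-ones; Ipc2BOTf/i-Pr2NEt should enolise only C5–H (the one readily enolisable C–H, its enolate being an aromatic 3-boryloxyfuran, while the enal has no γ-hydrogen because C1 is quaternary), and the boron enolate then adds to the tethered aldehyde through a six-membered chair transition state. The 11-membered carbocycle closes by 11-(enolendo)-exo-trig attack of C5 on the C4 carbonyl, giving a furanone-bridged 12-oxabicyclo[7.2.1]dodecane; the two cis alkenes and the planar furan hold C4 near C5, and high dilution suppresses oligomers. C4 and the quaternary C5 are set together: the furan ring locks the enolate with the methyl cis to O–B (Z-type), so the chair with the aldehyde substituent equatorial gives the methyl/hydroxyl-syn aldol, which is the C4–O/C5–O anti pair of the target (C5 is R by CIP here only because C6 is a ketone). The absolute sense (attack on the Si face of the aldehyde, 4R) is controlled by the isopinocampheyl ligands, because C1 is remote and its methyl and CH2CH2R groups are too alike to bias the closure. The step needs 1,2- over 1,4-addition, secured by the neopentylic β-carbon C2, and retention of the Z-enal geometry, secured by non-acidic conditions at −78 °C.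

Step 13
Reactants: 21 aldol macrocycle
Product: 22 4-O-(3-methylbut-2-enoyl) ester of 21
Conditions: 3-methylbut-2-enoyl chloride, pyridine, DMAP (cat.), CH2Cl2, 0 °C
Reagents that add atoms: 3-methylbut-2-enoyl chloride CC(C)=CC(=O)Cl
Why: Acylation of the only free hydroxyl (secondary C4–OH) under pyridine/DMAP, a base too weak to trigger retro-aldol cleavage or deconjugation of the senecioyl group.

Step 14
Reactants: 22 senecioate furanone
Product: 24 (1S,2Z,4R,5S,6Z,9Z)-9-[(tert-butyldiphenylsilyloxy)methyl]-5-hydroxy-1,5-dimethyl-4-(3-methylbut-2-enoyloxy)-1-(4-methylpent-3-en-1-yl)cycloundeca-2,6,9-trien-8-one, via allylic alcohol 23 (not isolated)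
Conditions: NaBH4, CeCl3·7H2O, MeOH, −40 °C; then 0.1 M HCl, THF/H2O, 0 °C
Reagents that add atoms: water O
Why: Luche 1,2-reduction of the vinylogous-ester carbonyl followed by acid-mediated allylic transposition (Stork–Danheiser type), in which loss of the C6 hydroxyl gives an oxocarbenium ion that water captures at C8 and the hemiketal opens to the C8 ketone and the C5 tertiary alcohol, the C6=C7 bond being cis because it was formed inside the five-membered ring and C5 being untouched.

Step 15
Reactants: 24 silyl-protected target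
Product: 25 target CNP0230506.4
Conditions: HF·pyridine, pyridine, THF, 0 °C to rt
Reagents that add atoms: none
Why: Fluoride-mediated cleavage of the primary silyl ether under buffered, non-basic conditions should spare the ester, the tertiary allylic alcohol and the dienone.

**Compound list**

1 | geraniol | CC(C)=CCC/C(C)=C/CO | starting material
2 | geranyl diethyl phosphate | CC(C)=CCC/C(C)=C/COP(=O)(OCC)OCC | intermediate
3 | tert-butyldimethyl(prop-2-yn-1-yloxy)silane | C#CCO[Si](C)(C)C(C)(C)C | starting material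
4 | diisobutyl[3-(tert-butyldimethylsilyloxy)prop-1-yn-1-yl]alane | CC(C)C[Al](CC(C)C)C#CCO[Si](C)(C)C(C)(C)C | intermediate
5 | (S)-tert-butyl[(4-ethenyl-4,8-dimethylnon-7-en-2-yn-1-yl)oxy]dimethylsilane | CC(C)=CCC[C@](C)(C#CCO[Si](C)(C)C(C)(C)C)C=C | intermediate
6 | tert-butyl{[(2Z,4S)-4-ethenyl-4,8-dimethylnona-2,7-dien-1-yl]oxy}dimethylsilane | CC(C)=CCC[C@](C)(/C=C\CO[Si](C)(C)C(C)(C)C)C=C | intermediate
7 | B-alkyl-9-borabicyclo[3.3.1]nonane from 6 (boron on the terminal carbon of the former vinyl group, quaternary carbon unchanged) | CC(C)=CCC[C@](C)(/C=C\CO[Si](C)(C)C(C)(C)C)CCB1C2CCCC1CCC2 | intermediate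
8 | (3S,4Z)-6-(tert-butyldimethylsilyloxy)-3-methyl-3-(4-methylpent-3-en-1-yl)hex-4-en-1-ol | CC(C)=CCC[C@](C)(/C=C\CO[Si](C)(C)C(C)(C)C)CCO | intermediate
9 | (3S,4Z)-6-(tert-butyldimethylsilyloxy)-3-methyl-3-(4-methylpent-3-en-1-yl)hex-4-enal | CC(C)=CCC[C@](C)(/C=C\CO[Si](C)(C)C(C)(C)C)CC=O | intermediate
10 | ethyl (2Z,5S,6Z)-8-(tert-butyldimethylsilyloxy)-2-iodo-5-methyl-5-(4-methylpent-3-en-1-yl)octa-2,6-dienoate | CC(C)=CCC[C@](C)(/C=C\CO[Si](C)(C)C(C)(C)C)C/C=C(\I)C(=O)OCC | intermediate
11 | (2Z,5S,6Z)-8-(tert-butyldimethylsilyloxy)-2-iodo-5-methyl-5-(4-methylpent-3-en-1-yl)octa-2,6-dien-1-ol | CC(C)=CCC[C@](C)(/C=C\CO[Si](C)(C)C(C)(C)C)C/C=C(\I)CO | intermediate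
12 | tert-butyldiphenylsilyl ether of 11 | CC(C)=CCC[C@](C)(/C=C\CO[Si](C)(C)C(C)(C)C)C/C=C(\I)CO[Si](c1ccccc1)(c1ccccc1)C(C)(C)C | intermediate
13 | but-3-yn-2-ol (racemic) | CC(O)C#C | starting material
14 | (6Z,9S,10Z)-12-(tert-butyldimethylsilyloxy)-6-[(tert-butyldiphenylsilyloxy)methyl]-2-hydroxy-9-methyl-9-(4-methylpent-3-en-1-yl)dodeca-6,10-dien-3-yn-5-one (both C2 epimers) | CC(C)=CCC[C@](C)(/C=C\CO[Si](C)(C)C(C)(C)C)C/C=C(/CO[Si](c1ccccc1)(c1ccccc1)C(C)(C)C)C(=O)C#CC(C)O | intermediate
15 | 3-(diethylamino) enone from 14 (β-amino enone) | CC(C)=CCC[C@](C)(/C=C\CO[Si](C)(C)C(C)(C)C)C/C=C(/CO[Si](c1ccccc1)(c1ccccc1)C(C)(C)C)C(=O)C=C(N(CC)CC)C(C)O | intermediate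
16 | 5-[(2Z,5S,6Z)-8-(tert-butyldimethylsilyloxy)-1-(tert-butyldiphenylsilyloxy)-5-methyl-5-(4-methylpent-3-en-1-yl)octa-2,6-dien-2-yl]-2-methylfuran-3(2H)-one (both furanone epimers) | CC(C)=CCC[C@](C)(/C=C\CO[Si](C)(C)C(C)(C)C)C/C=C(/CO[Si](c1ccccc1)(c1ccccc1)C(C)(C)C)C1=CC(=O)C(C)O1 | intermediate
17 | 5-[(2Z,5S,6Z)-1-(tert-butyldiphenylsilyloxy)-8-hydroxy-5-methyl-5-(4-methylpent-3-en-1-yl)octa-2,6-dien-2-yl]-2-methylfuran-3(2H)-one (both furanone epimers) | CC(C)=CCC[C@](C)(/C=C\CO)C/C=C(/CO[Si](c1ccccc1)(c1ccccc1)C(C)(C)C)C1=CC(=O)C(C)O1 | intermediate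
18 | (2Z,4S,6Z)-8-(tert-butyldiphenylsilyloxy)-4-methyl-7-(5-methyl-4-oxo-4,5-dihydrofuran-2-yl)-4-(4-methylpent-3-en-1-yl)octa-2,6-dienal (both furanone epimers) | CC(C)=CCC[C@](C)(/C=C\C=O)C/C=C(/CO[Si](c1ccccc1)(c1ccccc1)C(C)(C)C)C1=CC(=O)C(C)O1 | intermediate
19 | boron enolate of 18: 3-[bis(isopinocampheyl)boryloxy]-2-methylfuran form | CC(C)=CCC[C@](C)(/C=C\C=O)C/C=C(/CO[Si](c1ccccc1)(c1ccccc1)C(C)(C)C)c1cc(OB([C@@H]2C[C@@H]3C[C@H]([C@H]2C)C3(C)C)[C@@H]2C[C@@H]3C[C@H]([C@H]2C)C3(C)C)c(C)o1 | intermediate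
20 | boron aldolate: 4-O-bis(isopinocampheyl)boryl derivative of 21 | CC(C)=CCC[C@]1(C)/C=C\[C@@H](OB([C@@H]2C[C@@H]3C[C@H]([C@H]2C)C3(C)C)[C@@H]2C[C@@H]3C[C@H]([C@H]2C)C3(C)C)[C@@]2(C)OC(=CC2=O)/C(CO[Si](c3ccccc3)(c3ccccc3)C(C)(C)C)=C\C1 | intermediate
21 | (1S,2Z,4R,5R,9Z)-9-[(tert-butyldiphenylsilyloxy)methyl]-4-hydroxy-1,5-dimethyl-1-(4-methylpent-3-en-1-yl)-5,8-epoxycycloundeca-2,7,9-trien-6-one (route numbering; 2,5-bridged furan-3(2H)-one) | CC(C)=CCC[C@]1(C)/C=C\[C@@H](O)[C@@]2(C)OC(=CC2=O)/C(CO[Si](c3ccccc3)(c3ccccc3)C(C)(C)C)=C\C1 | intermediate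
22 | 4-O-(3-methylbut-2-enoyl) ester of 21 | CC(C)=CCC[C@]1(C)/C=C\[C@@H](OC(=O)C=C(C)C)[C@@]2(C)OC(=CC2=O)/C(CO[Si](c3ccccc3)(c3ccccc3)C(C)(C)C)=C\C1 | intermediate
23 | 6-hydroxy compound from 22 (C6 carbinol, either epimer) | CC(C)=CCC[C@]1(C)/C=C\[C@@H](OC(=O)C=C(C)C)[C@@]2(C)OC(=CC2O)/C(CO[Si](c3ccccc3)(c3ccccc3)C(C)(C)C)=C\C1 | intermediate
24 | (1S,2Z,4R,5S,6Z,9Z)-9-[(tert-butyldiphenylsilyloxy)methyl]-5-hydroxy-1,5-dimethyl-4-(3-methylbut-2-enoyloxy)-1-(4-methylpent-3-en-1-yl)cycloundeca-2,6,9-trien-8-one (route numbering) | CC(C)=CCC[C@]1(C)/C=C\[C@@H](OC(=O)C=C(C)C)[C@@](C)(O)/C=C\C(=O)/C(CO[Si](c2ccccc2)(c2ccccc2)C(C)(C)C)=C\C1 | intermediate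
25 | CNP0230506.4: (1S,2Z,4R,5S,6Z,9Z)-5-hydroxy-9-(hydroxymethyl)-1,5-dimethyl-4-(3-methylbut-2-enoyloxy)-1-(4-methylpent-3-en-1-yl)cycloundeca-2,6,9-trien-8-one (route numbering) | CC(C)=CCC[C@]1(C)/C=C\[C@@H](OC(=O)C=C(C)C)[C@@](C)(O)/C=C\C(=O)/C(CO)=C\C1 | target

**Step count and risks**

Total step count: 15. Longest linear sequence: 15 steps (geraniol 1 to target 25); 3 and 13 are purchased.

Steps most likely to fail:

Step 12 (proposed new method). An isopinocampheyl group may transfer hydride to the aldehyde before enolisation and ring closure occur. Intermolecular aldol oligomerisation may compete if dilution is insufficient. The enal may isomerise before closure, or the ligand-derived facial control may be weak or mismatched, so that the C4/C5-epimeric syn-aldol forms. Fallback with known acetal-template chemistry, setting out from 18 and returning at 21: the aldehyde of 18 is converted with (2R,4R)-2,4-bis(trimethylsilyloxy)pentane and catalytic TMSOTf (CH2Cl2, −78 °C) into the (4R,6R)-4,6-dimethyl-1,3-dioxane acetal F1. TBSOTf/Et3N then gives the 3-silyloxyfuran acetal F2. TiCl4 (CH2Cl2, −78 °C, high dilution) closes the ring by a Mukaiyama acetal-aldol reaction, the furan attacking the acetal carbon with inversion, opposite to the C–O bond next to the axial methyl group (this fixes 4R), to give the macrocyclic hydroxy ether F3. Dess–Martin oxidation gives the macrocyclic keto ether F4, and β-elimination with dibenzylammonium trifluoroacetate (benzene, 50 °C) releases 21, where the route resumes at step 13.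

Step 9. Oxidative addition and CO insertion may be slow at the hindered trisubstituted alkenyl iodide, so that CO-free alkynylation, capture of the acylpalladium by the free hydroxyl, or alkyne homocoupling takes over. Fallback, setting out from 12 and returning at 17: iodine–lithium exchange of 12 (t-BuLi, Et2O, −78 °C) and acylation of the alkenyllithium with N-methoxy-N-methyl-4-(tert-butyldimethylsilyloxy)pent-2-ynamide F5 gives the silyl-protected ynone F6. F5 is made from commercial tert-butyldimethyl(but-3-yn-2-yloxy)silane with n-BuLi and N-methoxy-N-methylcarbamoyl chloride. F6, under the conditions of step 10 with a longer acid stage, gives 17.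

Step 14. Hydride delivery to the vinylogous-ester carbonyl may be slow, so that borohydride attacks the senecioate or the conjugated π-system instead. On ionisation the cation may also undergo a 1,2-shift toward a furan before water captures it at C8. Fallback, setting out from 21 and returning at 24: hydroxyl-directed Evans–Saksena reduction of the free aldol 21 with Me4NBH(OAc)3 in MeCN/AcOH (−20 °C) delivers hydride intramolecularly to C6 before any ester is present, and the acidic medium and aqueous work-up complete the transposition to the diol enone F7. Selective acylation of the secondary C4 hydroxyl in the presence of the tertiary C5 hydroxyl (3-methylbut-2-enoyl chloride, pyridine, DMAP, 0 °C) gives 24.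

Further compounds
F1 | step 12 | (4R,6R)-4,6-dimethyl-1,3-dioxane acetal of 18 | CC(C)=CCC[C@](C)(/C=C\C1O[C@H](C)C[C@@H](C)O1)C/C=C(/CO[Si](c1ccccc1)(c1ccccc1)C(C)(C)C)C1=CC(=O)C(C)O1
F2 | step 12 | 3-(tert-butyldimethylsilyloxy)-2-methylfuran form of F1 | CC(C)=CCC[C@](C)(/C=C\C1O[C@H](C)C[C@@H](C)O1)C/C=C(/CO[Si](c1ccccc1)(c1ccccc1)C(C)(C)C)c1cc(O[Si](C)(C)C(C)(C)C)c(C)o1
F3 | step 12 | 4-O-[(2R,4R)-4-hydroxypentan-2-yl] ether of 21 | CC(C)=CCC[C@]1(C)/C=C\[C@@H](O[C@H](C)C[C@@H](C)O)[C@@]2(C)OC(=CC2=O)/C(CO[Si](c3ccccc3)(c3ccccc3)C(C)(C)C)=C\C1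
F4 | step 12 | 4-O-[(2R)-4-oxopentan-2-yl] ether of 21 | CC(C)=CCC[C@]1(C)/C=C\[C@@H](O[C@H](C)CC(C)=O)[C@@]2(C)OC(=CC2=O)/C(CO[Si](c3ccccc3)(c3ccccc3)C(C)(C)C)=C\C1
F5 | step 9 | N-methoxy-N-methyl-4-(tert-butyldimethylsilyloxy)pent-2-ynamide | CON(C)C(=O)C#CC(C)O[Si](C)(C)C(C)(C)C
F6 | step 9 | 2-O-tert-butyldimethylsilyl ether of 14 | CC(C)=CCC[C@](C)(/C=C\CO[Si](C)(C)C(C)(C)C)C/C=C(/CO[Si](c1ccccc1)(c1ccccc1)C(C)(C)C)C(=O)C#CC(C)O[Si](C)(C)C(C)(C)C
F7 | step 14 | 4,5-diol analogue of 24 (free C4 hydroxyl) | CC(C)=CCC[C@]1(C)/C=C\[C@@H](O)[C@@](C)(O)/C=C\C(=O)/C(CO[Si](c2ccccc2)(c2ccccc2)C(C)(C)C)=C\C1
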